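Late times were what I needed: the south-west flask had been followed to 12.0 min, and the question stood at 40 min.

the same everywhere: solid substrate 0.80 M

| charge | reagent | remark | time |
|---|---|---|---|
| south-west | 1.6 M | the very flask that is asked about, followed so far |  |
| south-east | 2.4 M | run made earlier |  |
| flask | 1.60 M |  | 40 min |

| run | time / min | solid substrate / % | single product / % | double product / % |
|---|---|---|---|---|
| south-west | 2.50 | 97.6 | 0 | 0.3 |
| south-west | 5.00 | 95.7 | 0 | 0.2 |
| south-west | 8.00 | 92.2 | 1.7 | 0.8 |
| south-west | 10.0 | 90.1 | 1.5 | 0.5 |
| south-west | 12.0 | 89.8 | 2.9 | 0.3 |
| south-east | 3.00 | 97.0 | 1.0 | 0.1 |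
| south-east | 6.00 | 93.7 | 1.3 | 0.9 |
| south-east | 12.0 | 88.0 | 2.8 | 0 |
| south-east | 20.0 | 82.2 | 5.9 | 0.5 |
| south-east | 40.0 | 66.3 | 13.8 | 6.8 |

(scatter of a reading: 0.5 percentage points)

- at the start none of the solid substrate is in solution
- a reading or a percentage of double product counts all its forms, free or not

- amount of solid substrate at 40 min, in percent of the solid substrate charged (only what is still solid)
- amount of single product at 40 min, in percent of the solid substrate charged
- amount of double product at 40 min, in percent of the solid substrate charged

Two pairs of numbers did not go together. The south-east run held 1.50 times the reagent of the south-west run, yet by 12.0 min it had lost 12.0% of its solid substrate against 10.2%, a ratio of 1.18. And at 40.0 min the south-east run had lost 33.7% of its solid, while its two products came to less, 20.6%.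

I cleared this by supposing a step ahead of the reagent: solid entering solution, with the missing 13.1% dissolved and waiting. So I worked with the fraction left and carried one quantity, the crawl, meaning solid substrate entering solution per litre per minute, read as an average over the south-east run: 0.00674 M min⁻¹. I took it as zero order, supposing it unchanged by the solid remaining and by the reagent. The fraction left is then one minus crawl times time over charge, which for the south-west flask gave 66.3%.

The forecast, which found dissolution “largely independent of reagent”, said 68.5% solid, 12% single product and 3.5% double product, its solid figure above mine. The flask gave 67.2%, 12.7% and 3.54%.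

    starting material + reagent → single product (k = 4.42 × 10⁻⁴ M⁻¹ s⁻¹)
    starting material ⇌ dormant form (K = 0.567, k = 8.12 × 10⁻⁵ s⁻¹)
    crystals ⇌ double product, rate k3*(cs3 - [double product]) while solid is left; crystals form when [double product] > cs3 (solubility = 0.530 M, k = 0.0712 s⁻¹)
    reagent + single product → double product (k = 1.82 × 10⁻⁴ M⁻¹ s⁻¹)
    solid substrate ⇌ starting material, rate k5*(cs5 - [starting material]) while solid is left; crystals form when [starting material] > cs5 (solubility = 0.460 M, k = 2.88 × 10⁻⁴ s⁻¹)

The south-west flask lost solid at 0.00656 M min⁻¹ on average, against my crawl of 0.00674 M min⁻¹. I put the same crawl on the neighbour flask charged with 0.48 M of solid substrate. On that smaller charge it leaves a lower fraction, 43.8%, and that neighbour flask gave 45.3%, an average loss of 0.00656 M min⁻¹. In percent of its own charge, that neighbour flask held 21.2% of single product at 40 min.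

Readings and results were generated by integration with made-up constants.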